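**Retrosynthetic overview**
- The oxirane C–O bond is cut first (3-exo-tet Williamson closure), which leads back to an (S)-bromohydrin tiglate.
- The tiglate C–O bond is made on the ring oxygen of a prochiral 3-aryloxetan-3-ol while bromide cleaves one of the two enantiotopic oxetane C–O bonds. This desymmetrisation sets the only stereocentre.
- The aryl angelate C–O bond comes from phenol-selective acylation with angelic anhydride.
- The aryl–C(quaternary) bond comes from the dianion of 2-bromo-4-methoxy-5-methylphenol and oxetan-3-one. The bromophenol comes from 4-methoxy-3-methylphenol.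
- Ring order: the arene and the oxetane are bought, the oxetane is opened in the last step, and the oxirane is the only ring formed.

Assumption: 1, 4, 7 and 9 are taken as catalogue chemicals, and the squaramide antipode that gives (S)-11 is found in a small trial run, since both antipodes are equally accessible.

**Step 1**
Reactants: 1 4-methoxy-3-methylphenol; 2 N-bromosuccinimide
Product: 3 2-bromo-4-methoxy-5-methylphenol
Conditions: NBS (1.0 equiv), dry MeCN, 0 °C, dark, 1 h
Reagents that add atoms: N-bromosuccinimide (2), O=C1CCC(=O)N1Br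
Why: Electrophilic aromatic bromination goes ortho to the OH, the strongest director, at the position that is also para to the methyl group, because the other ortho site is squeezed between OH and CH3 and the remaining CH is activated by OMe only.

**Step 2**
Reactants: 3 2-bromo-4-methoxy-5-methylphenol; 4 oxetan-3-one
Product: 6 3-(2-hydroxy-5-methoxy-4-methylphenyl)oxetan-3-ol, via dilithiated phenoxide 5 (not isolated)
Conditions: n-BuLi (2.2 equiv), Et2O, 0 to 23 °C, 1.5 h; then 4 (1.3 equiv), THF, −78 to 0 °C; sat. aq NH4Cl
Reagents that add atoms: oxetan-3-one (4), O=C1COC1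
Why: Deprotonation followed by bromine–lithium exchange gives the O,C-dilithio species, which adds 1,2 to the strained and very electrophilic ketone, and the base-stable oxetane leaves the new carbinol carbon prochiral with two enantiotopic CH2O arms.

**Step 3**
Reactants: 6 3-(2-hydroxy-5-methoxy-4-methylphenyl)oxetan-3-ol; 7 angelic anhydride
Product: 8 2-(3-hydroxyoxetan-3-yl)-4-methoxy-5-methylphenyl (2Z)-2-methylbut-2-enoate
Conditions: 7 (1.1 equiv), K2CO3 (1.5 equiv), acetone, 0 °C, 1–2 h, no DMAP
Reagents that add atoms: angelic anhydride (7), C/C=C(/C)C(=O)OC(=O)/C(C)=C\C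
Why: Chemoselective O-acylation of the phenoxide by an anhydride leaves the tertiary alcohol untouched, and the Z geometry is kept because no nucleophilic catalyst and no acid chloride/ketene pathway is present.

**Step 4**
Reactants: 8 2-(3-hydroxyoxetan-3-yl)-4-methoxy-5-methylphenyl (2Z)-2-methylbut-2-enoate; 9 tigloyl chloride
Product: 12 [(2R)-2-{5-methoxy-4-methyl-2-[(2Z)-2-methylbut-2-enoyloxy]phenyl}oxiran-2-yl]methyl (2E)-2-methylbut-2-enoate, via tigloyl bromide 10 (not isolated), via (S)-bromohydrin tiglate 11 (not isolated)
Conditions: 9 (1.25 equiv), Me3SiBr (1.2 equiv), neat, 23 °C, then Me3SiCl stripped in vacuo; 8, chiral tert-leucine arylpyrrolidine amide squaramide bearing a 3,5-bis(trifluoromethyl)anilino arm (10 mol %), TBME/PhMe, −40 °C; then Cs2CO3 (3 equiv), MeCN, −20 to 0 °C, same pot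
Reagents that add atoms: tigloyl chloride (9), C/C=C(\C)C(=O)Cl
Why: Proposed new method: an acyl bromide replaces a silyl bromide in a squaramide hydrogen-bond-donor-catalysed desymmetrising oxetane opening. The unhindered, strongly Lewis basic oxetane oxygen of 8 is acylated by 10, or protonated by the trace HBr that 10 regenerates each time it esterifies a freed primary alcohol, both paths converging on 11. The catalyst binds the bromide of the oxetanium ion pair and delivers it by SN2 to one of the two enantiotopic ring CH2 groups, which makes the tiglate C–O bond and fixes the carbinol carbon as (S) in 11 without touching any of its four bonds. The hindered tertiary OH stays free, and once the ring is open it can reach the anti-periplanar geometry that the intact oxetane forbids, so carbonate triggers a Thorpe–Ingold-accelerated 3-exo-tet Williamson closure that forms the oxirane C–O bond with the spatial arrangement kept. (S)-11 becomes (R)-12 only because the former CH2Br carbon drops in CIP rank. The closest known reaction types are the chiral squaramide-catalysed enantioselective opening of 3-substituted and 3,3-disubstituted oxetanes with Me3SiBr, the acyl halide cleavage of cyclic ethers, and the base closure of halohydrins.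

**Compound list**
1 | 4-methoxy-3-methylphenol | Oc1cc(C)c(OC)cc1 | starting material
2 | N-bromosuccinimide | O=C1CCC(=O)N1Br | starting material
3 | 2-bromo-4-methoxy-5-methylphenol | Oc1cc(C)c(OC)cc1Br | intermediate
4 | oxetan-3-one | O=C1COC1 | starting material
5 | lithium 2-lithio-4-methoxy-5-methylphenoxide | [Li]Oc1cc(C)c(OC)cc1[Li] | intermediate
6 | 3-(2-hydroxy-5-methoxy-4-methylphenyl)oxetan-3-ol | Oc1cc(C)c(OC)cc1C1(O)COC1 | intermediate
7 | angelic anhydride, (2Z)-2-methylbut-2-enoic anhydride | C/C=C(/C)C(=O)OC(=O)/C(C)=C\C | starting material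
8 | 2-(3-hydroxyoxetan-3-yl)-4-methoxy-5-methylphenyl (2Z)-2-methylbut-2-enoate | C/C=C(/C)C(=O)Oc1cc(C)c(OC)cc1C1(O)COC1 | intermediate
9 | tigloyl chloride, (2E)-2-methylbut-2-enoyl chloride | C/C=C(\C)C(=O)Cl | starting material
10 | tigloyl bromide, (2E)-2-methylbut-2-enoyl bromide | C/C=C(\C)C(=O)Br | intermediate
11 | (2S)-3-bromo-2-hydroxy-2-{5-methoxy-4-methyl-2-[(2Z)-2-methylbut-2-enoyloxy]phenyl}propyl (2E)-2-methylbut-2-enoate | C/C=C(/C)C(=O)Oc1cc(C)c(OC)cc1[C@](O)(COC(=O)/C(C)=C/C)CBr | intermediate
12 | [(2R)-2-{5-methoxy-4-methyl-2-[(2Z)-2-methylbut-2-enoyloxy]phenyl}oxiran-2-yl]methyl (2E)-2-methylbut-2-enoate | C/C=C(/C)C(=O)Oc1cc(C)c(OC)cc1[C@]1(COC(=O)/C(C)=C/C)CO1 | target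

**Total step count:** 4. **Longest linear sequence:** 4 (1 → 3 → 6 → 8 → 12).

**Steps most likely to fail**

**1. Step 4 (the proposed new step).**
- Risks:
  - An uncatalysed racemic opening could lower the ee.
  - The tertiary OH could be acylated or ionised by 10 or HBr.
  - At the closure stage the alkoxide could attack the aryl angelate, and the freed phenoxide would then close to a dihydrobenzofuran.
- The fallback uses known chemistry only (Suzuki–Miyaura coupling and Sharpless asymmetric epoxidation with in-pot esterification). It sets out from 3 and comes back at 12.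
- Compound 3 is lithiated to 5 as in step 2, trapped with B(OMe)3 and hydrolysed to (2-hydroxy-5-methoxy-4-methylphenyl)boronic acid F1.
- Coupling with commercial 2-bromoprop-2-en-1-ol (Pd(PPh3)4, Na2CO3, DME/H2O, 80 °C) gives 2-(3-hydroxyprop-1-en-2-yl)-4-methoxy-5-methylphenol F2.
- Phenol-selective acylation with 7 (K2CO3, acetone, 0 °C) gives 2-(3-hydroxyprop-1-en-2-yl)-4-methoxy-5-methylphenyl (2Z)-2-methylbut-2-enoate F3.
- Epoxidation with Ti(OiPr)4, L-(+)-diisopropyl tartrate, t-BuOOH and 4 Å MS in CH2Cl2 at −20 °C follows the same facial sense that turns allyl alcohol into (S)-glycidol. It gives 2-[(2S)-2-(hydroxymethyl)oxiran-2-yl]-4-methoxy-5-methylphenyl (2Z)-2-methylbut-2-enoate F4.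
- Adding 9 and Et3N to the same pot gives 12. The descriptor changes from S to R by CIP ranking only.

**2. Step 2.**
- Risks:
  - The bromine–lithium exchange on the electron-rich phenoxide may be sluggish.
  - The poorly soluble dianion may enolise 4.
  - The free phenol may open the oxetane on work-up.
- The fallback masks the phenol instead of carrying it as an anion. It sets out from 3 and comes back at 6.
- Benzyl bromide and K2CO3 in DMF give 1-(benzyloxy)-2-bromo-4-methoxy-5-methylbenzene F5.
- n-BuLi (1.05 equiv) in THF at −78 °C gives [2-(benzyloxy)-5-methoxy-4-methylphenyl]lithium F6.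
- Addition of F6 to 4 gives 3-[2-(benzyloxy)-5-methoxy-4-methylphenyl]oxetan-3-ol F7.
- Neutral hydrogenolysis (H2, Pd/C, EtOAc) then frees 6.

**3. Step 3.**
- Risks:
  - The angelate may isomerise from Z to E.
  - The acyl group may migrate under base from the phenol oxygen to the tied-back tertiary oxetanol.
- The fallback builds the acyl group on the phenol by carbonylation instead of transferring a preformed angeloyl unit. It sets out from 6 and comes back at 8.
- Compound 6, (Z)-2-bromobut-2-ene and CO (1 atm) are heated with Pd(OAc)2, Xantphos and Na2CO3 in toluene at 80 °C.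
- This is a phenoxycarbonylation of a vinyl bromide that keeps the alkene geometry and gives 8 directly, with no new compound on the way (entry F0).

**Further compounds**
F1 | step 4 | (2-hydroxy-5-methoxy-4-methylphenyl)boronic acid | OB(O)c1cc(OC)c(C)cc1O
F2 | step 4 | 2-(3-hydroxyprop-1-en-2-yl)-4-methoxy-5-methylphenol | Oc1cc(C)c(OC)cc1C(=C)CO
F3 | step 4 | 2-(3-hydroxyprop-1-en-2-yl)-4-methoxy-5-methylphenyl (2Z)-2-methylbut-2-enoate | C/C=C(/C)C(=O)Oc1cc(C)c(OC)cc1C(=C)CO
F4 | step 4 | 2-[(2S)-2-(hydroxymethyl)oxiran-2-yl]-4-methoxy-5-methylphenyl (2Z)-2-methylbut-2-enoate | C/C=C(/C)C(=O)Oc1cc(C)c(OC)cc1[C@]1(CO)CO1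
F5 | step 2 | 1-(benzyloxy)-2-bromo-4-methoxy-5-methylbenzene | Cc1cc(OCc2ccccc2)c(Br)cc1OC
F6 | step 2 | [2-(benzyloxy)-5-methoxy-4-methylphenyl]lithium | [Li]c1cc(OC)c(C)cc1OCc1ccccc1
F7 | step 2 | 3-[2-(benzyloxy)-5-methoxy-4-methylphenyl]oxetan-3-ol | Cc1cc(OCc2ccccc2)c(cc1OC)C1(O)COC1
F0 | step 3 | none | none
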